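## The problem

The target 14 is a 2,3-dihydro-1-benzofuran. Benzene ring A (C3a, C4 to C7, C7a) is fused along C3a–C7a to a dihydrofuran whose C2 carries ring B (3-hydroxy-4,5-dimethoxyphenyl) and whose C3 carries a methyl group trans to ring B. Ring A is 1,2,3,5-tetrasubstituted: O1 on C7a, a methoxy group on C7, an (E)-prop-1-enyl group on C5, and hydrogen on C4 and C6. The two stereocentres, C2 (S) and C3 (S), are contiguous. In an open-chain precursor they are a carbinol/methyl pair that one anti-selective carbonyl addition can set together, after which neither has to be touched. C2 is a benzylic ether carbon para to a methoxy group of ring B and can ionise in strong acid; the propenyl group is an electron-rich styrene that should arrive late and never meet acid. The single phenol of ring B sits beside two methyl ethers, so it cannot be revealed by demethylation and has to be carried protected from a commercial phenol. The feature that invites a cycloaddition is the sequence O1–C7a–C7(OMe)–C6(H)–C5(X): it is the C3 to C6 edge of a 3-alkoxy-4-methoxy-6-halopyridazine, and the two missing atoms, C3a and C4, are the carbons of an alkyne that the three-atom chain O1–C2–C3 holds next to the diazine.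

## Retrosynthesis

**14 to 12 and 13.** The C5–propenyl bond is cut first. Carrying the styrene through acid or a 200 °C step would endanger it, and building it from a carbonyl group would cost extra steps. The aryl chloride 12 is what the ring-forming step leaves at C5 in any case. The forward reaction is a stereoretentive coupling of 12 with the commercial (E)-alkenylboron salt 13 in the presence of a free phenol.

**12 to 11.** The O–CH2 bond of the acetal protecting group is cut. Placing this before the coupling means the acid needed for it never meets the propenyl group. The forward step must leave the benzylic ether at C2 and the aryl chloride alone.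

**11 to 9.** C3a–C7a and C4–C5 are cut and an N=N bridge is restored across C7a and C5. This opens both rings at once and leads to 9, an acyclic ether of a monocyclic chloropyridazine with a terminal alkyne. The neighbouring cuts (O1–C2 by displacement at the benzylic carbon, or C2–C3 by an ionic annulation) would create or endanger a stereocentre during ring closure. This cut forms none, so C2 and C3 can be set beforehand and carried through. The forward reaction asks only for heat and for a substrate that survives it.

**9 to 6 and 7.** The O1–C7a bond is cut, which is the C3–O bond of the diazine. Forming it by substitution on the heteroarene keeps the C2–O bond of alcohol 6 intact, so the configuration at C2 is retained; a displacement at C2 would invert or ionise that centre. Dichloride 7 is commercial. The forward reaction must put the alkoxide on C3, the chlorine-bearing carbon next to the methoxy-bearing one, and not on C6.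

**6 to 2 and 4.** The C2–C3 bond is cut. Addition of the chiral allenylindium reagent 5, made in the flask from mesylate 4, to aldehyde 2 sets both stereocentres and delivers the alkyne in one step. A crotylation would need a later alkene-to-alkyne conversion. The forward reaction needs anti selectivity and faithful transfer of chirality from 4.

**2 to 1, and 4 to 3.** Only the phenol protecting group and the sulfonate are removed. Both 1 and 3 are commercial.

## Roads not taken

**Alternative 1:** The cut is O1–C2 and C2–C3, a (4+1) annulation. In the forward step Cs2CO3 eliminates sulfinate from sulfone A2 to release the ortho-quinone methide A4 and deprotonates the benzylic sulfonium salt A3 (enantiomer chosen for the configuration of A1). The carbanionic carbon adds to the ethylidene carbon of A4 (C2–C3) and the phenoxide then displaces the sulfide (O1–C2), giving A1.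
- Merits: it is convergent, runs near room temperature, gives the trans ring by its mechanism, and both halves come from simple benzaldehydes.
- Weak points: both stereocentres and the absolute sense arise in one step from a stoichiometric chiral sulfide, through a betaine that may equilibrate before closure. A4 has a methyl group on its exocyclic carbon and can tautomerise to the ortho-vinylphenol before it is trapped.
- Comparison: it is milder and probably a step or two shorter, and in thermal risk it is better than the chosen plan. The chosen plan sets against this that its stereocentres come from a reagent-controlled addition of an enantiopure C4 unit, can be checked and purified at the stage of 6, and are untouched by ring formation.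

**Alternative 2:** The cut is C3–C3a, after adding a carboxyl carbon at C3, which leads back to flavanone A6. In the forward step PhI(OAc)2 and H2SO4 in HC(OMe)3 convert A6 into its enol ether and place trivalent iodine on the carbon that becomes C3. The ring A carbon then migrates to that carbon, contracting the pyranone and expelling the old carbonyl carbon as the methyl ester of A5.
- Merits: only one stereocentre has to be set before the key step, and the contraction gives the trans ester.
- Weak points: A5 carries CO2Me where the target has CH3, so three further steps (reduction, sulfonylation, hydride displacement) are needed. The medium is strongly acidic and oxidising, which threatens the silyl ether and the electron-rich ring B. The donor groups of ring B favour its own 1,2-shift (the isoflavone path) over the ring A shift. A6 can also open by retro-oxa-Michael reaction in acid and lose its configuration.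
- Comparison: it avoids high temperature but is longer and has a harsher, less selective key step; the chosen plan is preferred on step count and chemoselectivity.

**Alternative 3:** The cut is C3a–C4 and C7a–C7, with ring A grown on lactone A8. In the forward step the silyl ketene acetal A10 adds to bromopyrone ester A9, and loss of CO2 and silanol gives A7.
- Merits: the stereocentres are set at the lactone stage by mature chemistry, and pyrone cycloadditions of ketene acetals usually need less heat than alkoxy diazines.
- Weak points: A7 has bromine at C7 and an ester at C5, neither of which is the target's group. A methoxylation of an aryl bromide flanked by O1 and about three steps from ester to (E)-propenyl would follow. The cycloaddition is intermolecular, so its regiochemistry rests on polarity and not on a tether.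
- Comparison: its key step is likely milder, and in that respect it is as good or better. The chosen plan answers with a product that already has methoxy at C7 and a halogen exactly at C5, so two steps remain after the key step instead of about five.

Key step: step 5

Assumption: the (R)-mesylate 4 is taken to give the (aS)-allenylindium 5 and from it (1S,2S)-6 (anti SN2′ palladation, retentive transfer to indium, closed SE2′ addition); if the sense proved opposite, the enantiomeric butynol would be used.

## Route

Step 1
Reactants: 1 3-hydroxy-4,5-dimethoxybenzaldehyde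
Product: 2 3,4-dimethoxy-5-(methoxymethoxy)benzaldehyde
Conditions: MOMCl, i-Pr2NEt, CH2Cl2, 0 °C to rt
Reagents that add atoms: chloromethyl methyl ether, COCCl
Why: O-alkylation of a phenol to its methoxymethyl acetal; the aldehyde is inert to these conditions, and the MOM ether withstands the organometallic, basic and thermal steps that follow.

Step 2
Reactants: 3 (R)-but-3-yn-2-ol
Product: 4 (R)-but-3-yn-2-yl methanesulfonate
Conditions: MsCl, Et3N, CH2Cl2, −78 °C
Reagents that add atoms: methanesulfonyl chloride, CS(=O)(=O)Cl
Why: O-sulfonylation of a secondary propargylic alcohol; only the O–S bond forms, so the (R) configuration is kept, and the low temperature prevents solvolysis of the mesylate.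

Step 3
Reactants: 2 3,4-dimethoxy-5-(methoxymethoxy)benzaldehyde; 4 (R)-but-3-yn-2-yl methanesulfonate
Product: 6 (1S,2S)-1-[3,4-dimethoxy-5-(methoxymethoxy)phenyl]-2-methylbut-3-yn-1-ol, via allenylindium reagent 5 (not isolated)
Conditions: Pd(OAc)2 (5 mol %), PPh3 (5 mol %), InI (1.3 equiv), THF/HMPA (3:1), rt
Reagents that add atoms: none
Why: Palladium-catalysed, indium-mediated SE2′ propargylation of an aldehyde: zerovalent palladium formed in the flask displaces the mesylate in an anti SN2′ sense, InI takes over the allenyl group with retention to give 5 (trivalent indium), and 5 adds through a closed six-membered transition state. The (R) centre of 4 fixes the methyl-bearing carbon as S, and the anti preference of the closed transition state, with the aryl group turned away from the allene methyl, fixes the carbinol carbon as S.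

Step 4
Reactants: 6 (1S,2S)-1-[3,4-dimethoxy-5-(methoxymethoxy)phenyl]-2-methylbut-3-yn-1-ol; 7 3,6-dichloro-4-methoxypyridazine
Product: 9 6-chloro-3-{[(1S,2S)-1-[3,4-dimethoxy-5-(methoxymethoxy)phenyl]-2-methylbut-3-yn-1-yl]oxy}-4-methoxypyridazine, via sodium alkoxide 8 (not isolated)
Conditions: NaH (1.1 equiv), THF, 0 °C; then 7 (1.2 equiv), 0 °C to rt
Reagents that add atoms: none
Why: Nucleophilic aromatic substitution (addition–elimination) at C3 of the diazine with retention at the carbinol carbon, since its C–O bond is not broken. C3 should be preferred because the 4-methoxy group is conjugated through C5 with the C6=N1 unit and lowers its electrophilicity, while sodium held by N2 and the methoxy oxygen delivers the alkoxide to C3. The regiochemistry is to be proven on 9 by NOE (no contact expected between the ether methine and pyridazine H5) before the route goes on.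

Step 5
Reactants: 9 6-chloro-3-{[(1S,2S)-1-[3,4-dimethoxy-5-(methoxymethoxy)phenyl]-2-methylbut-3-yn-1-yl]oxy}-4-methoxypyridazine
Product: 11 (2S,3S)-5-chloro-2-[3,4-dimethoxy-5-(methoxymethoxy)phenyl]-7-methoxy-3-methyl-2,3-dihydro-1-benzofuran, via bridged diazabicyclooctatriene adduct 10 (not isolated)
Conditions: N,N-diethylaniline (degassed, 0.02 M), sealed tube, 200 °C
Reagents that add atoms: none
Why: Intramolecular inverse-electron-demand Diels–Alder reaction of a 1,2-diazine: the pyridazine reacts as the 4π component across C3 and C6 and the tethered terminal alkyne as the 2π component, giving bridged adduct 10, which at once and irreversibly expels N2 in a retro-(4+2) step and becomes aromatic. The closest known reaction type is the thermal closure of 3-(but-3-ynyloxy)-6-chloropyridazines to 5-chloro-2,3-dihydrobenzofurans. The dihydrofuran closes as the five-membered tether ring when the internal alkyne carbon bonds to the oxygen-bearing diazine carbon (C3a–C7a); ring A closes as the six-membered ring of the (4+2) addition (C3a–C7a and C4–C5) and is completed by loss of the N=N bridge. No stereocentre is created: the bridgehead centres of 10 vanish on aromatisation, and C2 and C3 lie outside the reacting π systems, so the anti relationship of 9 becomes the trans relationship of 11. The step needs regioselectivity (methoxy at C7, chlorine at C5), and the tether secures it, since only the internal alkyne carbon can reach the carbon that bears O1. It also needs the cycloaddition to outrun thermal cleavage of the benzylic ether: the chlorine lowers the diazine LUMO, the aryl and methyl groups on the tether favour the folded rotamer, high dilution suppresses bimolecular paths and the amine solvent scavenges traces of acid.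

Step 6
Reactants: 11 (2S,3S)-5-chloro-2-[3,4-dimethoxy-5-(methoxymethoxy)phenyl]-7-methoxy-3-methyl-2,3-dihydro-1-benzofuran
Product: 12 5-[(2S,3S)-5-chloro-7-methoxy-3-methyl-2,3-dihydro-1-benzofuran-2-yl]-2,3-dimethoxyphenol
Conditions: HCl (1.25 M in MeOH), THF, rt to 40 °C
Reagents that add atoms: none
Why: Acid-catalysed acetal exchange of an aryl MOM ether with methanol; aryl methyl ethers and the aryl chloride are inert, and the step is placed before the propenyl group exists so that no styrene meets acid. Should C2 ionise reversibly, it would re-close to the more stable trans isomer, and C3 is not involved.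

Step 7
Reactants: 12 5-[(2S,3S)-5-chloro-7-methoxy-3-methyl-2,3-dihydro-1-benzofuran-2-yl]-2,3-dimethoxyphenol; 13 potassium (E)-prop-1-enyltrifluoroborate
Product: 14 5-[(2S,3S)-7-methoxy-3-methyl-5-[(E)-prop-1-enyl]-2,3-dihydro-1-benzofuran-2-yl]-2,3-dimethoxyphenol
Conditions: Pd(OAc)2 (3 mol %), SPhos (6 mol %), K2CO3 (4 equiv), 1,4-dioxane/H2O (4:1), 90 °C
Reagents that add atoms: none
Why: Suzuki–Miyaura coupling of an aryl chloride with an alkenyltrifluoroborate under a bulky, electron-rich biarylphosphine catalyst that allows oxidative addition into the electron-rich C–Cl bond. Transmetalation and reductive elimination keep the (E) geometry, and the phenol is tolerated as its phenoxide.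

## Compound list

1 | 3-hydroxy-4,5-dimethoxybenzaldehyde | O=Cc1cc(O)c(OC)c(OC)c1 | starting material
2 | 3,4-dimethoxy-5-(methoxymethoxy)benzaldehyde | O=Cc1cc(OCOC)c(OC)c(OC)c1 | intermediate
3 | (R)-but-3-yn-2-ol | C#C[C@@H](C)O | starting material
4 | (R)-but-3-yn-2-yl methanesulfonate | C#C[C@@H](C)OS(C)(=O)=O | intermediate
5 | (aS)-buta-1,2-dien-1-yl(iodo)indium methanesulfonate (allenylindium reagent, trivalent indium, not isolated) | CC([H])=[C@@]=C([H])[In](I)OS(C)(=O)=O | intermediate
6 | (1S,2S)-1-[3,4-dimethoxy-5-(methoxymethoxy)phenyl]-2-methylbut-3-yn-1-ol | C#C[C@H](C)[C@@H](c1cc(OCOC)c(OC)c(OC)c1)O | intermediate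
7 | 3,6-dichloro-4-methoxypyridazine | COc1cc(Cl)nnc1Cl | starting material
8 | sodium (1S,2S)-1-[3,4-dimethoxy-5-(methoxymethoxy)phenyl]-2-methylbut-3-yn-1-olate (not isolated) | C#C[C@H](C)[C@@H](c1cc(OCOC)c(OC)c(OC)c1)[O-].[Na+] | intermediate
9 | 6-chloro-3-{[(1S,2S)-1-[3,4-dimethoxy-5-(methoxymethoxy)phenyl]-2-methylbut-3-yn-1-yl]oxy}-4-methoxypyridazine | C#C[C@H](C)[C@@H](c1cc(OCOC)c(OC)c(OC)c1)Oc1nnc(Cl)cc1OC | intermediate
10 | bridged (4+2) adduct of 9: a 2,3-diazabicyclo[2.2.2]octa-2,5,7-triene with the O1–C2–C3 chain fused across the future C3a–C7a bond, chlorine on the bridgehead that becomes C5 and methoxy on the carbon that becomes C7; C2 and C3 as in 9, both bridgehead configurations (not isolated) | O1[C@H](c4cc(OCOC)c(OC)c(OC)c4)[C@@H](C)C2=CC3(Cl)N=NC12C(OC)=C3 | intermediate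
11 | (2S,3S)-5-chloro-2-[3,4-dimethoxy-5-(methoxymethoxy)phenyl]-7-methoxy-3-methyl-2,3-dihydro-1-benzofuran | Clc1cc(OC)c2c(c1)[C@H](C)[C@@H](c1cc(OCOC)c(OC)c(OC)c1)O2 | intermediate
12 | 5-[(2S,3S)-5-chloro-7-methoxy-3-methyl-2,3-dihydro-1-benzofuran-2-yl]-2,3-dimethoxyphenol | Clc1cc(OC)c2c(c1)[C@H](C)[C@@H](c1cc(O)c(OC)c(OC)c1)O2 | intermediate
13 | potassium (E)-prop-1-enyltrifluoroborate | C/C=C/[B-](F)(F)F.[K+] | starting material
14 | 5-[(2S,3S)-7-methoxy-3-methyl-5-[(E)-prop-1-enyl]-2,3-dihydro-1-benzofuran-2-yl]-2,3-dimethoxyphenol | C/C=C/c1cc(OC)c2c(c1)[C@H](C)[C@@H](c1cc(O)c(OC)c(OC)c1)O2 | target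

## Step count and least certain steps

Total steps: 7. Longest linear sequence: 6 steps (1 to 2 to 6 to 9 to 11 to 12 to 14; the branch from 3 is equally long).

**Step 5 (key step).** The most likely failure is that ring closure is too slow at a temperature the substrate tolerates, because two alkoxy groups raise the diazine LUMO. On long heating, thermal scission of the benzylic C–O bond (retro-ene loss of the diazine through N2 and the C3 hydrogen, or ionisation toward the ring B-stabilised cation) would then outrun the cycloaddition.

The fallback sets out from 6 and returns at 11. Alkoxide 8 would be combined with symmetrical 3,6-dichloropyridazine to give 3-chloro-6-{[(1S,2S)-1-[3,4-dimethoxy-5-(methoxymethoxy)phenyl]-2-methylbut-3-yn-1-yl]oxy}pyridazine F1. This ether has no regiochemical question and only one donor on the diazine, and it belongs exactly to the substrate class for which the thermal closure is established. Heating F1 should therefore give (2S,3S)-5-chloro-2-[3,4-dimethoxy-5-(methoxymethoxy)phenyl]-3-methyl-2,3-dihydro-1-benzofuran F2 at lower temperature. The C7 oxygen would then be added in three steps: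
- Borylation with [Ir(OMe)(cod)]2, 4,4′-di-tert-butyl-2,2′-bipyridine and B2pin2 should go to C7–H and give the 7-(4,4,5,5-tetramethyl-1,3,2-dioxaborolan-2-yl) derivative F3. C4–H is flanked by C3a and chlorine, C6–H is ortho to chlorine, both C–H bonds of ring B have two ortho neighbours, and C7–H has only the tied-back ring oxygen beside it.
- Oxidation with NaBO3·4H2O should give (2S,3S)-5-chloro-2-[3,4-dimethoxy-5-(methoxymethoxy)phenyl]-3-methyl-2,3-dihydro-1-benzofuran-7-ol F4.
- Methylation with MeI and K2CO3 returns to 11.

**Step 4.** The alkoxide may enter partly or mainly at C6, which is less hindered and meta to the methoxy group, and a second substitution may follow.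

The fallback sets out from 6 and returns at 11. Alkoxide 8 would be combined with 3-chloro-4-methoxypyridazine, which has a single leaving group, to give 3-{[(1S,2S)-1-[3,4-dimethoxy-5-(methoxymethoxy)phenyl]-2-methylbut-3-yn-1-yl]oxy}-4-methoxypyridazine F5. Thermal closure, expected to need more forcing conditions without the chlorine, would give (2S,3S)-2-[3,4-dimethoxy-5-(methoxymethoxy)phenyl]-7-methoxy-3-methyl-2,3-dihydro-1-benzofuran F6. Borylation under the same iridium conditions should go to C5, the only C–H bond without an ortho substituent, giving the 5-(4,4,5,5-tetramethyl-1,3,2-dioxaborolan-2-yl) derivative F7. Chlorodeboronation with CuCl2 in MeOH/H2O returns to 11.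

**Step 3.** Facial discrimination at the conjugated aryl aldehyde may be poor (anti/syn erosion), and the allenylpalladium intermediate may partly racemise before transfer to indium.

The fallback sets out from 2 and returns at 6.
- Brown crotylboration of 2 with the (E)-crotylborane from (E)-but-2-ene, n-BuLi, KOt-Bu, (−)-Ipc2BOMe and BF3·OEt2 at −78 °C, with NaOH/H2O2 work-up, should give (1S,2S)-1-[3,4-dimethoxy-5-(methoxymethoxy)phenyl]-2-methylbut-3-en-1-ol F8 through a chair transition state.
- Silylation (TBSCl, imidazole) gives tert-butyl{[(1S,2S)-1-[3,4-dimethoxy-5-(methoxymethoxy)phenyl]-2-methylbut-3-en-1-yl]oxy}dimethylsilane F9.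
- Lemieux–Johnson cleavage (OsO4 cat., NaIO4, 2,6-lutidine) gives (2R,3S)-3-[tert-butyl(dimethyl)silyloxy]-3-[3,4-dimethoxy-5-(methoxymethoxy)phenyl]-2-methylpropanal F10.
- Ohira–Bestmann homologation (dimethyl (1-diazo-2-oxopropyl)phosphonate, K2CO3, MeOH, 0 °C) gives tert-butyl{[(1S,2S)-1-[3,4-dimethoxy-5-(methoxymethoxy)phenyl]-2-methylbut-3-yn-1-yl]oxy}dimethylsilane F11.
- TBAF returns to 6.

**Step 7.** Oxidative addition into the electron-rich aryl chloride may be slow while the substrate is present as a phenoxide, so that protodeboronation of the alkenylboron partner and catalyst decay compete.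

The fallback sets out from 11 and returns at 14. The same coupling would be run on the MOM ether 11 with 13 to give (2S,3S)-2-[3,4-dimethoxy-5-(methoxymethoxy)phenyl]-7-methoxy-3-methyl-5-[(E)-prop-1-enyl]-2,3-dihydro-1-benzofuran F12. The acetal would then be removed without Brønsted acid, by TMSOTf and 2,2′-bipyridyl in CH2Cl2 at 0 °C followed by water, so that the styrene is not exposed to protic acid.

## Further compounds

F1 | step 5 | 3-chloro-6-{[(1S,2S)-1-[3,4-dimethoxy-5-(methoxymethoxy)phenyl]-2-methylbut-3-yn-1-yl]oxy}pyridazine | C#C[C@H](C)[C@@H](c1cc(OCOC)c(OC)c(OC)c1)Oc1ccc(Cl)nn1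
F2 | step 5 | (2S,3S)-5-chloro-2-[3,4-dimethoxy-5-(methoxymethoxy)phenyl]-3-methyl-2,3-dihydro-1-benzofuran | Clc1ccc2c(c1)[C@H](C)[C@@H](c1cc(OCOC)c(OC)c(OC)c1)O2
F3 | step 5 | 2-{(2S,3S)-5-chloro-2-[3,4-dimethoxy-5-(methoxymethoxy)phenyl]-3-methyl-2,3-dihydro-1-benzofuran-7-yl}-4,4,5,5-tetramethyl-1,3,2-dioxaborolane | Clc1cc(B3OC(C)(C)C(C)(C)O3)c2c(c1)[C@H](C)[C@@H](c1cc(OCOC)c(OC)c(OC)c1)O2
F4 | step 5 | (2S,3S)-5-chloro-2-[3,4-dimethoxy-5-(methoxymethoxy)phenyl]-3-methyl-2,3-dihydro-1-benzofuran-7-ol | Clc1cc(O)c2c(c1)[C@H](C)[C@@H](c1cc(OCOC)c(OC)c(OC)c1)O2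
F5 | step 4 | 3-{[(1S,2S)-1-[3,4-dimethoxy-5-(methoxymethoxy)phenyl]-2-methylbut-3-yn-1-yl]oxy}-4-methoxypyridazine | C#C[C@H](C)[C@@H](c1cc(OCOC)c(OC)c(OC)c1)Oc1nnccc1OC
F6 | step 4 | (2S,3S)-2-[3,4-dimethoxy-5-(methoxymethoxy)phenyl]-7-methoxy-3-methyl-2,3-dihydro-1-benzofuran | c1cc(OC)c2c(c1)[C@H](C)[C@@H](c1cc(OCOC)c(OC)c(OC)c1)O2
F7 | step 4 | 2-{(2S,3S)-2-[3,4-dimethoxy-5-(methoxymethoxy)phenyl]-7-methoxy-3-methyl-2,3-dihydro-1-benzofuran-5-yl}-4,4,5,5-tetramethyl-1,3,2-dioxaborolane | CC1(C)OB(OC1(C)C)c1cc(OC)c2c(c1)[C@H](C)[C@@H](c1cc(OCOC)c(OC)c(OC)c1)O2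
F8 | step 3 | (1S,2S)-1-[3,4-dimethoxy-5-(methoxymethoxy)phenyl]-2-methylbut-3-en-1-ol | C=C[C@H](C)[C@@H](c1cc(OCOC)c(OC)c(OC)c1)O
F9 | step 3 | tert-butyl{[(1S,2S)-1-[3,4-dimethoxy-5-(methoxymethoxy)phenyl]-2-methylbut-3-en-1-yl]oxy}dimethylsilane | C=C[C@H](C)[C@@H](c1cc(OCOC)c(OC)c(OC)c1)O[Si](C)(C)C(C)(C)C
F10 | step 3 | (2R,3S)-3-[tert-butyl(dimethyl)silyloxy]-3-[3,4-dimethoxy-5-(methoxymethoxy)phenyl]-2-methylpropanal | O=C[C@H](C)[C@@H](c1cc(OCOC)c(OC)c(OC)c1)O[Si](C)(C)C(C)(C)C
F11 | step 3 | tert-butyl{[(1S,2S)-1-[3,4-dimethoxy-5-(methoxymethoxy)phenyl]-2-methylbut-3-yn-1-yl]oxy}dimethylsilane | C#C[C@H](C)[C@@H](c1cc(OCOC)c(OC)c(OC)c1)O[Si](C)(C)C(C)(C)C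
F12 | step 7 | (2S,3S)-2-[3,4-dimethoxy-5-(methoxymethoxy)phenyl]-7-methoxy-3-methyl-5-[(E)-prop-1-enyl]-2,3-dihydro-1-benzofuran | C/C=C/c1cc(OC)c2c(c1)[C@H](C)[C@@H](c1cc(OCOC)c(OC)c(OC)c1)O2
A1 | alternative 1 | (2S,3S)-5-bromo-2-[3,4-dimethoxy-5-(triisopropylsilyloxy)phenyl]-7-methoxy-3-methyl-2,3-dihydro-1-benzofuran | Brc1cc(OC)c2c(c1)[C@H](C)[C@@H](c1cc(O[Si](C(C)C)(C(C)C)C(C)C)c(OC)c(OC)c1)O2
A2 | alternative 1 | 4-bromo-2-methoxy-6-[1-(4-methylbenzenesulfonyl)ethyl]phenol (racemic) | CC(c1cc(Br)cc(OC)c1O)S(=O)(=O)c1ccc(C)cc1
A3 | alternative 1 | 1-{[3,4-dimethoxy-5-(triisopropylsilyloxy)phenyl]methyl}-trans-2,5-dimethylthiolan-1-ium tetrafluoroborate (from one enantiomer of a C2-symmetric sulfide; the structure does not show its hand) | CC1CCC(C)[S+]1Cc1cc(O[Si](C(C)C)(C(C)C)C(C)C)c(OC)c(OC)c1.F[B-](F)(F)F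
A4 | alternative 1 | 4-bromo-6-ethylidene-2-methoxycyclohexa-2,4-dien-1-one (transient; ethylidene geometry not fixed) | CC=C1C=C(Br)C=C(OC)C1=O
A5 | alternative 2 | methyl (2S,3S)-5-bromo-2-[3,4-dimethoxy-5-(triisopropylsilyloxy)phenyl]-7-methoxy-2,3-dihydro-1-benzofuran-3-carboxylate (trans) | Brc1cc(OC)c2c(c1)[C@H](C(=O)OC)[C@@H](c1cc(O[Si](C(C)C)(C(C)C)C(C)C)c(OC)c(OC)c1)O2
A6 | alternative 2 | (2S)-6-bromo-2-[3,4-dimethoxy-5-(triisopropylsilyloxy)phenyl]-8-methoxy-2,3-dihydro-4H-chromen-4-one | O=C1C[C@@H](c2cc(O[Si](C(C)C)(C(C)C)C(C)C)c(OC)c(OC)c2)Oc2c(OC)cc(Br)cc12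
A7 | alternative 3 | methyl (2S,3S)-7-bromo-2-[3,4-dimethoxy-5-(methoxymethoxy)phenyl]-3-methyl-2,3-dihydro-1-benzofuran-5-carboxylate | COC(=O)c1cc(Br)c2c(c1)[C@H](C)[C@@H](c1cc(OCOC)c(OC)c(OC)c1)O2
A8 | alternative 3 | (4S,5S)-5-[3,4-dimethoxy-5-(methoxymethoxy)phenyl]-4-methyloxolan-2-one | O=C1C[C@H](C)[C@@H](c2cc(OCOC)c(OC)c(OC)c2)O1
A9 | alternative 3 | methyl 3-bromo-2-oxo-2H-pyran-5-carboxylate | COC(=O)C1=COC(=O)C(Br)=C1
A10 | alternative 3 | tert-butyl({(4S,5S)-5-[3,4-dimethoxy-5-(methoxymethoxy)phenyl]-4-methyl-4,5-dihydrofuran-2-yl}oxy)dimethylsilane | CC(C)(C)[Si](C)(C)OC1=C[C@H](C)[C@@H](c2cc(OCOC)c(OC)c(OC)c2)O1
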